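**Retrosynthetic overview**

- The target is the all-cis (2S,4R,6S)-tetrahydropyran (O1, C2 arylethyl, C4 OH, C6 ring B); the last operations are acetate methanolysis and hydrogenolysis of three benzyl ethers.
- Key disconnection O1–C2: ring A, its CH2CH2 tether, C2 and C3 of the tetrahydropyran are the carbon skeleton of zingerone, so C2 is carried as a ketone carbonyl and O1 as a triethylsilyl ether oxygen on C6; reductive etherification closes the ring.
- Disconnection C3–C4: a 1,3-anti Mukaiyama aldol joins the kinetic enol silane of O-benzylzingerone to (S)-3-aryl-3-(triethylsilyloxy)propanal, so C4 is set from C6.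
- C6 is set by asymmetric transfer hydrogenation of the aroylacetate obtained by crossed Claisen condensation of benzylated methyl 3-O-methylgallate with ethyl acetate.
- Ring order: rings A and B are bought; the tetrahydropyran is the only ring formed, in step 10.

Key step: step 10

Assumption: methyl 3,4-dihydroxy-5-methoxybenzoate is taken as the commercial source of ring B, because a Claisen route to the aroylacetate avoids the aryl migration that electron-rich benzaldehydes tend to show on diazoacetate homologation; open-chain compounds are numbered C1 (next to ring A) to C7 (next to ring B).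

**Route**

Step 1
Reactants: 1 methyl 3,4-dihydroxy-5-methoxybenzoate
Product: 2 methyl 3,4-bis(benzyloxy)-5-methoxybenzoate
Conditions: BnBr (2.4 equiv), K2CO3 (3 equiv), DMF, 60 °C
Reagents that add atoms: benzyl bromide, BrCc1ccccc1
Why: Williamson ether synthesis; the two phenoxides formed with K2CO3 should displace bromide from benzyl bromide while the methyl ester is untouched.

Step 2
Reactants: 2 methyl 3,4-bis(benzyloxy)-5-methoxybenzoate; 3 ethyl acetate
Product: 5 ethyl 3-[3,4-bis(benzyloxy)-5-methoxyphenyl]-3-oxopropanoate, via lithium enolate of ethyl acetate 4 (not isolated)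
Conditions: EtOAc (2.5 equiv), LiN(SiMe3)2 (3.5 equiv), THF, −78 °C; then ester 2, −78 °C → rt; 1 M HCl
Reagents that add atoms: none
Why: Crossed Claisen condensation; the preformed ester enolate should acylate on the non-enolisable aryl ester, and deprotonation of the β-keto ester by the excess base drives the acyl transfer to completion.

Step 3
Reactants: 5 ethyl 3-[3,4-bis(benzyloxy)-5-methoxyphenyl]-3-oxopropanoate
Product: 6 ethyl (S)-3-[3,4-bis(benzyloxy)-5-methoxyphenyl]-3-hydroxypropanoate
Conditions: RuCl(p-cymene)[(S,S)-TsDPEN] (1 mol %), HCO2H/Et3N (5:2), DMF, 40 °C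
Reagents that add atoms: none
Why: Noyori asymmetric transfer hydrogenation; the (S,S)-TsDPEN ruthenium hydride should deliver hydride to the aryl ketone face fixed by the contact between the p-cymene ligand and the aryl group, which gives the S carbinol as with acetophenone, and benzyl ethers and the ester are inert.

Step 4
Reactants: 6 ethyl (S)-3-[3,4-bis(benzyloxy)-5-methoxyphenyl]-3-hydroxypropanoate
Product: 7 ethyl (S)-3-[3,4-bis(benzyloxy)-5-methoxyphenyl]-3-(triethylsilyloxy)propanoate
Conditions: TESCl, imidazole, DMF, 0 °C → rt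
Reagents that add atoms: chlorotriethylsilane, CC[Si](Cl)(CC)CC
Why: Imidazole-promoted O-silylation of a secondary benzylic alcohol; the stereocentre is not touched.

Step 5
Reactants: 7 ethyl (S)-3-[3,4-bis(benzyloxy)-5-methoxyphenyl]-3-(triethylsilyloxy)propanoate
Product: 8 (S)-3-[3,4-bis(benzyloxy)-5-methoxyphenyl]-3-(triethylsilyloxy)propanal
Conditions: iBu2AlH (1.1 equiv), CH2Cl2, −78 °C; MeOH, then aq potassium sodium tartrate
Reagents that add atoms: none
Why: Partial reduction of an ester with iBu2AlH; the tetrahedral aluminium hemiacetal should persist at −78 °C and release the aldehyde only on work-up, and the crude aldehyde is used at once.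

Step 6
Reactants: 9 zingerone, 4-(4-hydroxy-3-methoxyphenyl)butan-2-one
Product: 10 4-(4-benzyloxy-3-methoxyphenyl)butan-2-one
Conditions: BnBr, K2CO3, DMF, rt
Reagents that add atoms: benzyl bromide, BrCc1ccccc1
Why: Williamson ether synthesis on the phenol; the ketone is not alkylated by carbonate at room temperature.

Step 7
Reactants: 10 4-(4-benzyloxy-3-methoxyphenyl)butan-2-one
Product: 12 4-(4-benzyloxy-3-methoxyphenyl)-2-(trimethylsilyloxy)but-1-ene, via terminal lithium enolate 11 (not isolated)
Conditions: LiN(iPr)2 (1.1 equiv), THF, −78 °C; then TMSCl, −78 → 0 °C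
Reagents that add atoms: chlorotrimethylsilane, C[Si](C)(C)Cl
Why: Kinetic enolisation; the hindered amide base should remove a methyl proton rather than a C2 methylene proton at −78 °C, and O-silylation traps the terminal enolate as the enol silane.

Step 8
Reactants: 8 (S)-3-[3,4-bis(benzyloxy)-5-methoxyphenyl]-3-(triethylsilyloxy)propanal; 12 4-(4-benzyloxy-3-methoxyphenyl)-2-(trimethylsilyloxy)but-1-ene
Product: 13 (5S,7S)-7-[3,4-bis(benzyloxy)-5-methoxyphenyl]-1-(4-benzyloxy-3-methoxyphenyl)-5-hydroxy-7-(triethylsilyloxy)heptan-3-one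
Conditions: BF3·OEt2 (1.1 equiv), CH2Cl2, −78 °C; aq NaHCO3
Reagents that add atoms: none
Why: Mukaiyama aldol through an open transition state; the BF3-bound aldehyde should react from the conformer in which the C7–O and C=O dipoles are opposed, so the enol silane attacks the face away from the aryl group and the new C5 carbinol is anti to the C7 oxygen (5S), any C5 epimer being removed by chromatography.

Step 9
Reactants: 13 (5S,7S)-7-[3,4-bis(benzyloxy)-5-methoxyphenyl]-1-(4-benzyloxy-3-methoxyphenyl)-5-hydroxy-7-(triethylsilyloxy)heptan-3-one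
Product: 14 (5S,7S)-5-acetoxy-7-[3,4-bis(benzyloxy)-5-methoxyphenyl]-1-(4-benzyloxy-3-methoxyphenyl)-7-(triethylsilyloxy)heptan-3-one
Conditions: Ac2O, pyridine, DMAP (cat.), CH2Cl2, 0 °C
Reagents that add atoms: acetic anhydride, CC(=O)OC(C)=O
Why: DMAP-catalysed acylation of a secondary alcohol; it is kept cold and short so that the β-acetoxy ketone does not eliminate.

Step 10
Reactants: 14 (5S,7S)-5-acetoxy-7-[3,4-bis(benzyloxy)-5-methoxyphenyl]-1-(4-benzyloxy-3-methoxyphenyl)-7-(triethylsilyloxy)heptan-3-one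
Product: 16 (2S,4R,6S)-2-[2-(4-benzyloxy-3-methoxyphenyl)ethyl]-6-[3,4-bis(benzyloxy)-5-methoxyphenyl]tetrahydropyran-4-yl acetate, via cyclic oxocarbenium bromide 15 (not isolated)
Conditions: BiBr3 (0.2 equiv), Et3SiH (3 equiv), MeCN, −30 → 0 °C
Reagents that add atoms: none
Why: BiBr3 with Et3SiH supplies the acid that activates the C3 ketone; the oxygen of the C7 triethylsilyl ether adds to the carbonyl carbon, the silyl group is lost and the cyclic adduct ionises to oxocarbenium ion 15, which Et3SiH reduces, the silicon ending as hexaethyldisiloxane. This is the known BiBr3/Et3SiH reductive etherification of δ-trialkylsilyloxy ketones to cis-2,6-disubstituted tetrahydropyrans, which has 2-aryl examples. The tetrahydropyran closes by 6-exo-trig attack of oxygen on the carbonyl carbon, which forms the O1–C2 bond. The new stereocentre C2 is controlled by the ring: in the half-chair of 15 the cis-disposed C6 aryl and C4 acetoxy groups are both pseudo-equatorial, hydride enters axially through a chair-like transition state, and the arylethyl chain ends equatorial (2S, all-cis). The step needs reduction of the oxocarbenium ion in preference to ionisation of the benzylic C6–O1 bond and to loss of the C4 acetate through the enol ether; the low temperature, the excess of silane and the fact that only the para oxygen of ring B donates to the benzylic carbon should secure this.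

Step 11
Reactants: 16 (2S,4R,6S)-2-[2-(4-benzyloxy-3-methoxyphenyl)ethyl]-6-[3,4-bis(benzyloxy)-5-methoxyphenyl]tetrahydropyran-4-yl acetate
Product: 17 (2S,4R,6S)-2-[2-(4-benzyloxy-3-methoxyphenyl)ethyl]-6-[3,4-bis(benzyloxy)-5-methoxyphenyl]tetrahydropyran-4-ol
Conditions: K2CO3 (0.3 equiv), MeOH/THF, 0 °C → rt
Reagents that add atoms: none
Why: Base-catalysed transesterification (Zemplén-type methanolysis) of a secondary acetate; no ring stereocentre is epimerisable, and it is done before the air-sensitive catechol is unmasked.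

Step 12
Reactants: 17 (2S,4R,6S)-2-[2-(4-benzyloxy-3-methoxyphenyl)ethyl]-6-[3,4-bis(benzyloxy)-5-methoxyphenyl]tetrahydropyran-4-ol
Product: 18 (2S,4R,6S)-6-(3,4-dihydroxy-5-methoxyphenyl)-2-[2-(4-hydroxy-3-methoxyphenyl)ethyl]tetrahydropyran-4-ol, the target
Conditions: H2 (1 atm), Pd/C, EtOAc/MeOH, rt
Reagents that add atoms: none
Why: Catalytic hydrogenolysis of aryl benzyl ethers; under neutral conditions at 1 atm these should cleave much faster than the dialkyl benzylic C6–O1 bond of the ring.

**Compound list**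

1 | methyl 3,4-dihydroxy-5-methoxybenzoate | COC(=O)c1cc(O)c(O)c(OC)c1 | starting material
2 | methyl 3,4-bis(benzyloxy)-5-methoxybenzoate | COC(=O)c1cc(OCc2ccccc2)c(OCc2ccccc2)c(OC)c1 | intermediate
3 | ethyl acetate | CCOC(C)=O | starting material
4 | lithium enolate of ethyl acetate | C=C(O[Li])OCC | intermediate
5 | ethyl 3-[3,4-bis(benzyloxy)-5-methoxyphenyl]-3-oxopropanoate | CCOC(=O)CC(=O)c1cc(OCc2ccccc2)c(OCc2ccccc2)c(OC)c1 | intermediate
6 | ethyl (S)-3-[3,4-bis(benzyloxy)-5-methoxyphenyl]-3-hydroxypropanoate | CCOC(=O)C[C@H](O)c1cc(OCc2ccccc2)c(OCc2ccccc2)c(OC)c1 | intermediate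
7 | ethyl (S)-3-[3,4-bis(benzyloxy)-5-methoxyphenyl]-3-(triethylsilyloxy)propanoate | CCOC(=O)C[C@H](O[Si](CC)(CC)CC)c1cc(OCc2ccccc2)c(OCc2ccccc2)c(OC)c1 | intermediate
8 | (S)-3-[3,4-bis(benzyloxy)-5-methoxyphenyl]-3-(triethylsilyloxy)propanal | O=CC[C@H](O[Si](CC)(CC)CC)c1cc(OCc2ccccc2)c(OCc2ccccc2)c(OC)c1 | intermediate
9 | zingerone, 4-(4-hydroxy-3-methoxyphenyl)butan-2-one | COc1cc(CCC(C)=O)ccc1O | starting material
10 | 4-(4-benzyloxy-3-methoxyphenyl)butan-2-one | COc1cc(CCC(C)=O)ccc1OCc1ccccc1 | intermediate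
11 | terminal lithium enolate of 10 | COc1cc(CCC(=C)O[Li])ccc1OCc1ccccc1 | intermediate
12 | 4-(4-benzyloxy-3-methoxyphenyl)-2-(trimethylsilyloxy)but-1-ene | COc1cc(CCC(=C)O[Si](C)(C)C)ccc1OCc1ccccc1 | intermediate
13 | (5S,7S)-7-[3,4-bis(benzyloxy)-5-methoxyphenyl]-1-(4-benzyloxy-3-methoxyphenyl)-5-hydroxy-7-(triethylsilyloxy)heptan-3-one | COc1cc(CCC(=O)C[C@@H](O)C[C@@H](c2cc(OCc3ccccc3)c(OCc3ccccc3)c(OC)c2)O[Si](CC)(CC)CC)ccc1OCc1ccccc1 | intermediate
14 | (5S,7S)-5-acetoxy-7-[3,4-bis(benzyloxy)-5-methoxyphenyl]-1-(4-benzyloxy-3-methoxyphenyl)-7-(triethylsilyloxy)heptan-3-one | COc1cc(CCC(=O)C[C@@H](OC(C)=O)C[C@@H](c2cc(OCc3ccccc3)c(OCc3ccccc3)c(OC)c2)O[Si](CC)(CC)CC)ccc1OCc1ccccc1 | intermediate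
15 | (4S,6S)-4-acetoxy-2-[2-(4-benzyloxy-3-methoxyphenyl)ethyl]-6-[3,4-bis(benzyloxy)-5-methoxyphenyl]-3,4,5,6-tetrahydro-2H-pyran-1-ium bromide (C2=O1 oxocarbenium ion) | COc1cc(CCC2=[O+][C@H](c3cc(OCc4ccccc4)c(OCc4ccccc4)c(OC)c3)C[C@H](OC(C)=O)C2)ccc1OCc1ccccc1.[Br-] | intermediate
16 | (2S,4R,6S)-2-[2-(4-benzyloxy-3-methoxyphenyl)ethyl]-6-[3,4-bis(benzyloxy)-5-methoxyphenyl]tetrahydropyran-4-yl acetate | COc1cc(CC[C@H]2C[C@@H](OC(C)=O)C[C@@H](c3cc(OCc4ccccc4)c(OCc4ccccc4)c(OC)c3)O2)ccc1OCc1ccccc1 | intermediate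
17 | (2S,4R,6S)-2-[2-(4-benzyloxy-3-methoxyphenyl)ethyl]-6-[3,4-bis(benzyloxy)-5-methoxyphenyl]tetrahydropyran-4-ol | COc1cc(CC[C@H]2C[C@@H](O)C[C@@H](c3cc(OCc4ccccc4)c(OCc4ccccc4)c(OC)c3)O2)ccc1OCc1ccccc1 | intermediate
18 | (2S,4R,6S)-6-(3,4-dihydroxy-5-methoxyphenyl)-2-[2-(4-hydroxy-3-methoxyphenyl)ethyl]tetrahydropyran-4-ol | COc1cc(CC[C@H]2C[C@@H](O)C[C@@H](c3cc(O)c(O)c(OC)c3)O2)ccc1O | target

**Step count**

Total: 12 steps. Longest linear sequence: 10 steps (steps 1 to 5, then 8 to 12).

**Steps most likely to fail**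

Step 10. What may go wrong: acid-induced ionisation of the electron-rich benzylic C6–O bond followed by silane reduction to a ring-opened product, loss of the C4 acetate through the enol ether of the oxocarbenium ion, or direct reduction of the ketone before closure. Fallback: separate ring closure from reduction. It sets out from 14. Pyridinium p-toluenesulfonate in MeOH with trimethyl orthoformate should remove the silyl group and convert the resulting hemiketal into the cyclic methyl ketal F1. Reduction of this ketal with Et3SiH and TMSOTf in CH2Cl2 at −78 °C then passes through the same oxocarbenium ion at a temperature where the benzylic ether should not ionise, and returns to the route at 16.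

Step 8. What may go wrong: weak 1,3-induction from the non-chelating β-silyloxy group, which would give poor facial selectivity at C5, and BF3-induced loss of the benzylic silyl ether with β-elimination. Fallback: make the C5 configuration irrelevant at the aldol stage and correct it on the ring. It sets out from 8 and lithium enolate 11, combined in THF at −78 °C without a Lewis acid, which should give 13 together with its C5 epimer, the (5R,7S)-aldol F2. The mixture is carried through steps 9 to 11: acetylation gives 14 and the (5R,7S)-acetate F3, reductive etherification gives 16 and the C4-epimeric (2S,4S,6S)-acetate F4, and methanolysis gives 17 and the axial (2S,4S,6S)-alcohol F5. Oxidation of the alcohol mixture with Dess–Martin periodinane converges on one compound, the cis-2,6-disubstituted tetrahydropyran-4-one F6. NaBH4 in MeOH at −40 °C should add hydride axially and give the equatorial alcohol, which is 17, where the fallback rejoins the route.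

Step 5. What may go wrong: over-reduction to the primary alcohol, or β-elimination of silanol from the aldehyde during work-up. Fallback: a two-step redox sequence. It sets out from 7, which LiBH4 in THF/MeOH at 0 °C should reduce fully to the primary alcohol F7. Parikh–Doering oxidation (SO3·pyridine, DMSO, iPr2NEt, 0 °C) under buffered, non-acidic conditions returns 8, which is used at once.

**Further compounds**

F1 | step 10 | (4S,6S)-2-[2-(4-benzyloxy-3-methoxyphenyl)ethyl]-6-[3,4-bis(benzyloxy)-5-methoxyphenyl]-2-methoxytetrahydropyran-4-yl acetate, both C2 epimers | COc1cc(CCC2(OC)C[C@@H](OC(C)=O)C[C@@H](c3cc(OCc4ccccc4)c(OCc4ccccc4)c(OC)c3)O2)ccc1OCc1ccccc1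
F2 | step 8 | (5R,7S)-7-[3,4-bis(benzyloxy)-5-methoxyphenyl]-1-(4-benzyloxy-3-methoxyphenyl)-5-hydroxy-7-(triethylsilyloxy)heptan-3-one | COc1cc(CCC(=O)C[C@H](O)C[C@@H](c2cc(OCc3ccccc3)c(OCc3ccccc3)c(OC)c2)O[Si](CC)(CC)CC)ccc1OCc1ccccc1
F3 | step 8 | (5R,7S)-5-acetoxy-7-[3,4-bis(benzyloxy)-5-methoxyphenyl]-1-(4-benzyloxy-3-methoxyphenyl)-7-(triethylsilyloxy)heptan-3-one | COc1cc(CCC(=O)C[C@H](OC(C)=O)C[C@@H](c2cc(OCc3ccccc3)c(OCc3ccccc3)c(OC)c2)O[Si](CC)(CC)CC)ccc1OCc1ccccc1
F4 | step 8 | (2S,4S,6S)-2-[2-(4-benzyloxy-3-methoxyphenyl)ethyl]-6-[3,4-bis(benzyloxy)-5-methoxyphenyl]tetrahydropyran-4-yl acetate | COc1cc(CC[C@H]2C[C@H](OC(C)=O)C[C@@H](c3cc(OCc4ccccc4)c(OCc4ccccc4)c(OC)c3)O2)ccc1OCc1ccccc1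
F5 | step 8 | (2S,4S,6S)-2-[2-(4-benzyloxy-3-methoxyphenyl)ethyl]-6-[3,4-bis(benzyloxy)-5-methoxyphenyl]tetrahydropyran-4-ol | COc1cc(CC[C@H]2C[C@H](O)C[C@@H](c3cc(OCc4ccccc4)c(OCc4ccccc4)c(OC)c3)O2)ccc1OCc1ccccc1
F6 | step 8 | (2S,6S)-2-[2-(4-benzyloxy-3-methoxyphenyl)ethyl]-6-[3,4-bis(benzyloxy)-5-methoxyphenyl]tetrahydropyran-4-one | COc1cc(CC[C@H]2CC(=O)C[C@@H](c3cc(OCc4ccccc4)c(OCc4ccccc4)c(OC)c3)O2)ccc1OCc1ccccc1
F7 | step 5 | (S)-3-[3,4-bis(benzyloxy)-5-methoxyphenyl]-3-(triethylsilyloxy)propan-1-ol | OCC[C@H](O[Si](CC)(CC)CC)c1cc(OCc2ccccc2)c(OCc2ccccc2)c(OC)c1
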